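Disconnection at the C12–C13 single bond of the polyene: heteroxanthin ⇒ fragment A (C16: ring A, the 3,5,6-trihydroxy ring, with C7–C12 ending in the terminal alkyne C11≡C12–H) + fragment B (C24: ring B, the acetylenic ring, with C7'–C15' and C15–C13 ending in the methyl-capped alkyne CH3–C13≡C14).
Enabling feature: C11=C12–C13(CH3)=C14 is an (E,E)-1,3-diene whose CH carbon C12 (of a 1,2-disubstituted olefin) is bonded to the methyl-bearing inner carbon C13 (of a trisubstituted olefin); this is the retron of a reductive coupling of a terminal alkyne with a 1-propynyl group, a union of two alkyne carbons of like polarity that sets both olefin geometries in the same operation.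
Both fragments go back to one C15 ynenal (ring + C7–C11), made from (4R,6R)-actinol by enol triflate formation and Sonogashira coupling with the C6 enynol; fragment B then needs two Horner–Wadsworth–Emmons extensions (C5 nitrile, then C4 propargyl).
Fragment A: alkyne homologation at C11, hydroxyl-directed syn-epoxidation of C5=C6, trans-diaxial hydrolysis at C5, hydroxyl-directed trans-reduction of C7≡C8.
Ring order: no carbocycle is built (rings A and B are both the actinol ring); transient rings are the C5–C6 epoxide (formed in step 11, opened in step 12) and the titanacyclopropene and titanacyclopentadiene of step 15 (formed and cleaved in one flask).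

Key step: step 15

Assumption: (4R,6R)-actinol 1 and the C5 nitrile phosphonate 8 are taken as purchasable building blocks; 8 is sold as an E/Z mixture, so the (13'E) isomer would be secured by separation at nitrile 10.

Step 1
Reactants: 1 (4R,6R)-actinol
Product: 2 (4R,6R)-4-[(tert-butyldimethylsilyl)oxy]-2,2,6-trimethylcyclohexan-1-one
Conditions: TBSCl, imidazole, DMF, rt
Reagents that add atoms: tert-butyldimethylsilyl chloride, CC(C)(C)[Si](C)(C)Cl
Why: Silyl ether formation masks the only O–H before enolate chemistry and touches no stereocentre.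

Step 2
Reactants: 2 (4R,6R)-4-[(tert-butyldimethylsilyl)oxy]-2,2,6-trimethylcyclohexan-1-one
Product: 4 (4R)-4-[(tert-butyldimethylsilyl)oxy]-2,6,6-trimethylcyclohex-1-en-1-yl trifluoromethanesulfonate, via lithium enolate 3 (not isolated)
Conditions: LiN(iPr)2, THF, −78 °C; then PhNTf2, −78 °C → rt
Reagents that add atoms: N-phenylbis(trifluoromethanesulfonimide), O=S(=O)(N(c1ccccc1)S(=O)(=O)C(F)(F)F)C(F)(F)F
Why: Enol triflate formation is regiochemically unambiguous because the ketone can enolise only toward the methyl-bearing carbon (the other α-carbon is quaternary), which erases that stereocentre on purpose and leaves the silyloxy carbon untouched.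

Step 3
Reactants: 4 (4R)-enol triflate; 5 (2E)-3-methylpent-2-en-4-yn-1-ol
Product: 6 (2E)-5-[(4R)-4-[(tert-butyldimethylsilyl)oxy]-2,6,6-trimethylcyclohex-1-en-1-yl]-3-methylpent-2-en-4-yn-1-ol
Conditions: Pd(PPh3)4 (cat.), CuI (cat.), Et3N, DMF, rt
Reagents that add atoms: none
Why: Sonogashira coupling of the vinyl triflate with the terminal alkyne forms the ring–C7 bond with retention of the (E)-geometry of the enynol and tolerates the free primary alcohol.

Step 4
Reactants: 6 C15 dienynol
Product: 7 (2E)-5-[(4R)-4-[(tert-butyldimethylsilyl)oxy]-2,6,6-trimethylcyclohex-1-en-1-yl]-3-methylpent-2-en-4-ynal (C15 ynenal)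
Conditions: MnO2, CH2Cl2, rt
Reagents that add atoms: none
Why: MnO2 oxidation is selective for the allylic alcohol and should leave the silyl ether, the alkyne and the olefin geometry unchanged.

Step 5
Reactants: 7 C15 ynenal; 8 diethyl [(2E)-3-cyano-2-methylprop-2-en-1-yl]phosphonate
Product: 10 (2E,4E,6E)-9-[(4R)-4-[(tert-butyldimethylsilyl)oxy]-2,6,6-trimethylcyclohex-1-en-1-yl]-3,7-dimethylnona-2,4,6-trien-8-ynenitrile, via phosphonate carbanion sodium salt 9 (not isolated)
Conditions: NaH, THF, 0 °C; then 7, 0 °C → rt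
Reagents that add atoms: none
Why: Horner–Wadsworth–Emmons olefination with the allylic phosphonate carbanion should give the new C11'=C12' olefin as the (E)-isomer, the C13'=C14' geometry coming from the reagent and any (13'Z) isomer being removed by chromatography.

Step 6
Reactants: 10 C20 nitrile
Product: 11 (2E,4E,6E)-9-[(4R)-4-[(tert-butyldimethylsilyl)oxy]-2,6,6-trimethylcyclohex-1-en-1-yl]-3,7-dimethylnona-2,4,6-trien-8-ynal (C20 aldehyde)
Conditions: iBu2AlH, CH2Cl2, −78 °C; then aq. KNaC4H4O6 (potassium sodium tartrate), rt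
Reagents that add atoms: water, O
Why: Partial nitrile reduction stops at the N-aluminio imine, which is hydrolysed on work-up to the aldehyde while the silyl ether and the enyne are inert at −78 °C.

Step 7
Reactants: 12 1-bromobut-2-yne; 13 triethyl phosphite
Product: 14 diethyl but-2-yn-1-ylphosphonate
Conditions: neat, 120 °C
Reagents that add atoms: none
Why: Michaelis–Arbuzov reaction of the primary propargylic bromide gives the phosphonate with loss of bromoethane.

Step 8
Reactants: 11 C20 aldehyde; 14 diethyl but-2-yn-1-ylphosphonate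
Product: 16 fragment B tert-butyl{[(1R)-4-[(3E,5E,7E,9E)-3,7-dimethyltrideca-3,5,7,9-tetraene-1,11-diyn-1-yl]-3,5,5-trimethylcyclohex-3-en-1-yl]oxy}dimethylsilane, via phosphonate carbanion sodium salt 15 (not isolated)
Conditions: NaN(SiMe3)2, THF, −78 °C; then 11, −78 → 0 °C
Reagents that add atoms: none
Why: Horner–Wadsworth–Emmons olefination with the propargylic phosphonate carbanion, kept cold to suppress propargyl–allenyl isomerisation, should give the (E)-C15'=C15 olefin and installs the CH3–C13≡C14 unit for the key step.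

Step 9
Reactants: 7 C15 ynenal
Product: 17 tert-butyldimethyl{[(1R)-3,5,5-trimethyl-4-[(3E)-3-methylhex-3-ene-1,5-diyn-1-yl]cyclohex-3-en-1-yl]oxy}silane
Conditions: Me3SiCHN2, LiN(iPr)2, THF, −78 °C; then 7, −78 °C → rt
Reagents that add atoms: (trimethylsilyl)diazomethane, C[Si](C)(C)C=[N+]=[N-]
Why: Colvin rearrangement (addition of the lithiated diazo reagent, Peterson elimination, loss of N2 and 1,2-hydrogen shift of the alkylidene carbene) converts the aldehyde into the terminal alkyne C11≡C12–H with the C9=C10 geometry intact.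

Step 10
Reactants: 17 silyl-protected enediyne
Product: 18 (1R)-3,5,5-trimethyl-4-[(3E)-3-methylhex-3-ene-1,5-diyn-1-yl]cyclohex-3-en-1-ol
Conditions: Bu4NF, THF, 0 °C → rt
Reagents that add atoms: none
Why: Fluoride desilylation frees the C3 hydroxyl that must direct the next step, and the (E)-enediyne (which cannot cycloaromatise) is stable to these conditions.

Step 11
Reactants: 18 hydroxy enediyne
Product: 19 (1S,3S,6S)-1,5,5-trimethyl-6-[(3E)-3-methylhex-3-ene-1,5-diyn-1-yl]-7-oxabicyclo[4.1.0]heptan-3-ol (epoxide oxygen cis to the hydroxyl)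
Conditions: VO(acac)2 (cat.), tBuOOH, CH2Cl2, 0 °C → rt
Reagents that add atoms: tert-butyl hydroperoxide, CC(C)(C)OO
Why: Hydroxyl-directed epoxidation: the homoallylic C3 alkoxide binds the vanadium peroxide and delivers oxygen to the C5=C6 olefin on its own face, which sets C5 and C6, while the undirected, electron-poor C9=C10 olefin and the alkynes are left alone.

Step 12
Reactants: 19 syn-epoxy alcohol
Product: 20 (1S,2R,4S)-2,6,6-trimethyl-1-[(3E)-3-methylhex-3-ene-1,5-diyn-1-yl]cyclohexane-1,2,4-triol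
Conditions: HClO4 (cat.), THF/H2O, 0 °C
Reagents that add atoms: water, O
Why: Acid-catalysed epoxide hydrolysis by trans-diaxial opening: water should attack C5 opposite the epoxide oxygen (inversion at C5, retention at C6) because only this path leads directly to the chair with the C3 hydroxyl equatorial and because C6 is shielded by the quaternary C1 and less able to carry charge with its alkynyl substituent, giving the 5-hydroxyl trans to both the 3- and 6-hydroxyls.

Step 13
Reactants: 20 triol enediyne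
Product: 21 (1R,2R,4S)-2,6,6-trimethyl-1-[(1E,3E)-3-methylhexa-1,3-dien-5-yn-1-yl]cyclohexane-1,2,4-triol
Conditions: NaAlH2(OCH2CH2OMe)2, THF, 0 °C → rt; then aq. KNaC4H4O6
Reagents that add atoms: none
Why: Hydroxyl-directed trans-hydroalumination of a propargylic alcohol: the C6 alkoxide carries the aluminium hydride and delivers hydride to C7 only, so protonolysis should give the (7E)-olefin while the undirected C11≡C12 alkyne and the C9=C10 olefin are untouched.

Step 14
Reactants: 21 triol dienyne
Product: 22 fragment A (1R,2R,4S)-2,6,6-trimethyl-1-[(1E,3E)-3-methylhexa-1,3-dien-5-yn-1-yl]-1,2,4-tris[(trimethylsilyl)oxy]cyclohexane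
Conditions: Me3SiOTf, Et3N, CH2Cl2, −78 → 0 °C
Reagents that add atoms: trimethylsilyl trifluoromethanesulfonate, C[Si](C)(C)OS(=O)(=O)C(F)(F)F
Why: Exhaustive silyl ether formation with the silyl triflate in the presence of base removes all three O–H protons, including the two hindered tertiary ones, which would otherwise protonate the titanium–carbon bonds of the key step.

Step 15
Reactants: 16 fragment B; 22 fragment A
Product: 25 3'-O-(tert-butyldimethylsilyl)-3,5,6-tris-O-(trimethylsilyl)heteroxanthin, via titanacyclopropene 23 (not isolated), via titanacyclopentadiene 24 (not isolated)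
Conditions: 16, ClTi(OiPr)3, c-C5H9MgCl, PhMe/Et2O, −78 → −30 °C; then 22, −78 → −30 °C; then aq. NaHCO3, 0 °C; dark, argon
Reagents that add atoms: none
Why: Proposed new method: the mechanism is ligand exchange of (η2-cyclopentene)Ti(OiPr)2, made in the flask, with the CH3–C13≡C14 alkyne of 16 to give titanacyclopropene 23, insertion of the terminal alkyne of 22 into the less hindered Ti–C13 bond to give titanacyclopentadiene 24 (new C12–C13 bond, titanium on C11 and C14), and stereoretentive protonolysis of both Ti–C bonds. The closest known reaction type is the titanium alkoxide-mediated reductive cross-coupling of an internal alkyne with a terminal alkyne to a trisubstituted (E,E)-1,3-diene, extended here to polyene-conjugated partners; two alkyne carbons of like polarity are joined because divalent titanium supplies the two electrons. No ring of the target is closed: the only rings formed are the three- and five-membered titanacycles (oxidative cyclisation at titanium), both cleaved in the same flask. No stereocentre is created, but two olefin geometries are set, since each alkyne undergoes syn addition of titanium and carbon inside the metallacycle, so that protonolysis leaves C10 trans to C13 (11E) and C15 trans to C12 with the methyl cis to C15 (13E). The step needs site selectivity among three alkynes, secured by forming the titanium complex on 16 before 22 is added (cross-coupling over homocoupling) and by the shielding of C7'≡C8' by the tetrasubstituted ring B carbon C6', the geminal dimethyl group on C1' and the C9' methyl. It also needs regioselectivity of insertion, secured by the alkenyl substituents preferring the titanium-bound carbons C11 and C14 and by H and CH3, the smallest groups, sitting on the carbons that form the new bond, while the silyl ethers remove every O–H that could protonate the Ti–C bonds.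

Step 16
Reactants: 25 silyl-protected heteroxanthin
Product: 26 heteroxanthin, (3S,5R,6R,3'R)-7',8'-didehydro-5,6-dihydro-β,β-carotene-3,3',5,6-tetrol
Conditions: Bu4NF, THF, 0 °C → rt; dark, argon
Reagents that add atoms: none
Why: Fluoride-mediated global desilylation removes the secondary silyl ether and the three trimethylsilyl ethers without acid, so the tertiary allylic C6 alcohol and the all-E polyene are not exposed to cation-forming conditions and no stereocentre is affected.

Compound list
1 | (4R,6R)-4-hydroxy-2,2,6-trimethylcyclohexan-1-one ((4R,6R)-actinol) | O=C1C(C)(C)C[C@H](O)C[C@H]1C | starting material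
2 | (4R,6R)-4-[(tert-butyldimethylsilyl)oxy]-2,2,6-trimethylcyclohexan-1-one | O=C1C(C)(C)C[C@H](O[Si](C)(C)C(C)(C)C)C[C@H]1C | intermediate
3 | lithium (4R)-4-[(tert-butyldimethylsilyl)oxy]-2,6,6-trimethylcyclohex-1-en-1-olate (not isolated) | CC1=C(O[Li])C(C)(C)C[C@H](O[Si](C)(C)C(C)(C)C)C1 | intermediate
4 | (4R)-4-[(tert-butyldimethylsilyl)oxy]-2,6,6-trimethylcyclohex-1-en-1-yl trifluoromethanesulfonate | CC1=C(OS(=O)(=O)C(F)(F)F)C(C)(C)C[C@H](O[Si](C)(C)C(C)(C)C)C1 | intermediate
5 | (2E)-3-methylpent-2-en-4-yn-1-ol | C#C/C(C)=C/CO | starting material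
6 | (2E)-5-[(4R)-4-[(tert-butyldimethylsilyl)oxy]-2,6,6-trimethylcyclohex-1-en-1-yl]-3-methylpent-2-en-4-yn-1-ol | CC1=C(C#C/C(C)=C/CO)C(C)(C)C[C@H](O[Si](C)(C)C(C)(C)C)C1 | intermediate
7 | (2E)-5-[(4R)-4-[(tert-butyldimethylsilyl)oxy]-2,6,6-trimethylcyclohex-1-en-1-yl]-3-methylpent-2-en-4-ynal (C15 ynenal) | CC1=C(C#C/C(C)=C/C=O)C(C)(C)C[C@H](O[Si](C)(C)C(C)(C)C)C1 | intermediate
8 | diethyl [(2E)-3-cyano-2-methylprop-2-en-1-yl]phosphonate | CCOP(=O)(OCC)C/C(C)=C/C#N | starting material
9 | sodium salt of the carbanion of 8 (not isolated) | [Na+].CCOP(=O)(OCC)[CH-]/C(C)=C/C#N | intermediate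
10 | (2E,4E,6E)-9-[(4R)-4-[(tert-butyldimethylsilyl)oxy]-2,6,6-trimethylcyclohex-1-en-1-yl]-3,7-dimethylnona-2,4,6-trien-8-ynenitrile | CC1=C(C#C/C(C)=C/C=C/C(C)=C/C#N)C(C)(C)C[C@H](O[Si](C)(C)C(C)(C)C)C1 | intermediate
11 | (2E,4E,6E)-9-[(4R)-4-[(tert-butyldimethylsilyl)oxy]-2,6,6-trimethylcyclohex-1-en-1-yl]-3,7-dimethylnona-2,4,6-trien-8-ynal (C20 aldehyde) | CC1=C(C#C/C(C)=C/C=C/C(C)=C/C=O)C(C)(C)C[C@H](O[Si](C)(C)C(C)(C)C)C1 | intermediate
12 | 1-bromobut-2-yne | CC#CCBr | starting material
13 | triethyl phosphite | CCOP(OCC)OCC | starting material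
14 | diethyl but-2-yn-1-ylphosphonate | CCOP(=O)(OCC)CC#CC | intermediate
15 | sodium salt of the carbanion of 14 (not isolated) | [Na+].CCOP(=O)(OCC)[CH-]C#CC | intermediate
16 | fragment B, tert-butyl{[(1R)-4-[(3E,5E,7E,9E)-3,7-dimethyltrideca-3,5,7,9-tetraene-1,11-diyn-1-yl]-3,5,5-trimethylcyclohex-3-en-1-yl]oxy}dimethylsilane | CC1=C(C#C/C(C)=C/C=C/C(C)=C/C=C/C#CC)C(C)(C)C[C@H](O[Si](C)(C)C(C)(C)C)C1 | intermediate
17 | tert-butyldimethyl{[(1R)-3,5,5-trimethyl-4-[(3E)-3-methylhex-3-ene-1,5-diyn-1-yl]cyclohex-3-en-1-yl]oxy}silane | CC1=C(C#C/C(C)=C/C#C)C(C)(C)C[C@H](O[Si](C)(C)C(C)(C)C)C1 | intermediate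
18 | (1R)-3,5,5-trimethyl-4-[(3E)-3-methylhex-3-ene-1,5-diyn-1-yl]cyclohex-3-en-1-ol | CC1=C(C#C/C(C)=C/C#C)C(C)(C)C[C@H](O)C1 | intermediate
19 | (1S,3S,6S)-1,5,5-trimethyl-6-[(3E)-3-methylhex-3-ene-1,5-diyn-1-yl]-7-oxabicyclo[4.1.0]heptan-3-ol (epoxide cis to the hydroxyl) | C#C/C=C(C)/C#C[C@@]12C(C)(C)C[C@H](O)C[C@]1(C)O2 | intermediate
20 | (1S,2R,4S)-2,6,6-trimethyl-1-[(3E)-3-methylhex-3-ene-1,5-diyn-1-yl]cyclohexane-1,2,4-triol | C#C/C=C(C)/C#C[C@@]1(O)C(C)(C)C[C@H](O)C[C@@]1(C)O | intermediate
21 | (1R,2R,4S)-2,6,6-trimethyl-1-[(1E,3E)-3-methylhexa-1,3-dien-5-yn-1-yl]cyclohexane-1,2,4-triol | C#C/C=C(C)/C=C/[C@@]1(O)C(C)(C)C[C@H](O)C[C@@]1(C)O | intermediate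
22 | fragment A, (1R,2R,4S)-2,6,6-trimethyl-1-[(1E,3E)-3-methylhexa-1,3-dien-5-yn-1-yl]-1,2,4-tris[(trimethylsilyl)oxy]cyclohexane | C#C/C=C(C)/C=C/[C@@]1(O[Si](C)(C)C)C(C)(C)C[C@H](O[Si](C)(C)C)C[C@@]1(C)O[Si](C)(C)C | intermediate
23 | titanacyclopropene of 16: diisopropoxytitanium bound to C13 and C14 (not isolated) | CC1=C(/C=C/C=C(C)/C=C/C=C(C)/C#CC2=C(C)C[C@@H](O[Si](C)(C)C(C)(C)C)CC2(C)C)[Ti]1(OC(C)C)OC(C)C | intermediate
24 | titanacyclopentadiene: ring Ti–C11=C12–C13(CH3)=C14, diisopropoxytitanium, fragment A residue on C11, fragment B residue on C14 (not isolated) | CC1=C(/C=C/C=C(C)/C=C/C=C(C)/C#CC2=C(C)C[C@@H](O[Si](C)(C)C(C)(C)C)CC2(C)C)[Ti](OC(C)C)(OC(C)C)C(/C=C(C)/C=C/[C@@]2(O[Si](C)(C)C)C(C)(C)C[C@H](O[Si](C)(C)C)C[C@@]2(C)O[Si](C)(C)C)=C1 | intermediate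
25 | 3'-O-(tert-butyldimethylsilyl)-3,5,6-tris-O-(trimethylsilyl)heteroxanthin | CC1=C(C#C/C(C)=C/C=C/C(C)=C/C=C/C=C(C)/C=C/C=C(C)/C=C/[C@@]2(O[Si](C)(C)C)C(C)(C)C[C@H](O[Si](C)(C)C)C[C@@]2(C)O[Si](C)(C)C)C(C)(C)C[C@H](O[Si](C)(C)C(C)(C)C)C1 | intermediate
26 | heteroxanthin, (3S,5R,6R,3'R)-7',8'-didehydro-5,6-dihydro-β,β-carotene-3,3',5,6-tetrol | CC1=C(C#C/C(C)=C/C=C/C(C)=C/C=C/C=C(C)/C=C/C=C(C)/C=C/[C@@]2(O)C(C)(C)C[C@H](O)C[C@@]2(C)O)C(C)(C)C[C@H](O)C1 | target

Total step count: 16.
Longest linear sequence: 12 steps (steps 1–4 and 9–16, from actinol 1).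

Steps most likely to fail

Step 15 (Proposed new method). What may go wrong: complexation of titanium at the ring B alkyne or at the polyene instead of C13≡C14, proton transfer from the terminal alkyne of 22 to the titanium alkyne complex, and homocoupling of either partner. The fallback uses known palladium chemistry at a geminal dibromide; it sets out from 11 and 22 and comes back at 25. Aldehyde 11 would be extended by two carbons in a Wittig reaction with Ph3P=CHCHO (toluene, 80 °C) to (2E,4E,6E,8E)-11-[(4R)-4-[(tert-butyldimethylsilyl)oxy]-2,6,6-trimethylcyclohex-1-en-1-yl]-5,9-dimethylundeca-2,4,6,8-tetraen-10-ynal F1, and dibromo-olefination (CBr4, PPh3, CH2Cl2, 0 °C) would give the 1,1-dibromoalkene F2. Alkyne 22 would be hydrozirconated with Cp2Zr(H)Cl (THF, rt) to the (E)-alkenylzirconocene chloride F3, which after addition of ZnBr2 should undergo Negishi coupling with F2 under Pd(DPEphos)Cl2 catalysis selectively at the bromine trans to the chain, giving the (13Z)-13-bromo-20-nor analogue of 25 F4. Methylation of F4 with Me2Zn and Pd(PtBu3)2 (THF, rt) should then replace the remaining bromine with retention and give 25.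

Step 12. What may go wrong: ionisation at the propargylic C6 instead of attack at C5, with loss of regio- and stereocontrol at C5 and C6 or rearrangement of the tertiary propargylic alcohol. The fallback moves the epoxide opening to the ynenal stage, where the conjugated carbonyl group withdraws electron density from the alkyne and should suppress ionisation at C6; it sets out from 7 and comes back at 20. Ynenal 7 would be desilylated (HF·pyridine, THF, 0 °C) to (2E)-5-[(4R)-4-hydroxy-2,6,6-trimethylcyclohex-1-en-1-yl]-3-methylpent-2-en-4-ynal F5, epoxidised under the conditions of step 11 to the syn-epoxy ynenal F6, and hydrolysed (HClO4 cat., THF/H2O, 0 °C) to (2E)-3-methyl-5-[(1S,2R,4S)-1,2,4-trihydroxy-2,6,6-trimethylcyclohexyl]pent-2-en-4-ynal F7. Colvin homologation of F7 with excess LiC(N2)SiMe3 (THF, −78 °C → rt, the hydroxyls carried as lithium alkoxides) would then give 20.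

Step 8. What may go wrong: poor E/Z selectivity at C15'=C15 and propargyl-to-allenyl isomerisation of the phosphonate carbanion. The fallback builds the enyne by olefination and cross-coupling instead; it sets out from 11 and comes back at 16. Takai olefination of 11 (CHI3, CrCl2, THF, 0 °C) should give the (E)-vinyl iodide tert-butyl{[(1R)-4-[(3E,5E,7E,9E)-10-iodo-3,7-dimethyldeca-3,5,7,9-tetraen-1-yn-1-yl]-3,5,5-trimethylcyclohex-3-en-1-yl]oxy}dimethylsilane F8, and Sonogashira coupling of F8 with propyne (Pd(PPh3)4, CuI, Et3N, THF, rt) would give 16.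

Further compounds
F1 | step 15 | (2E,4E,6E,8E)-11-[(4R)-4-[(tert-butyldimethylsilyl)oxy]-2,6,6-trimethylcyclohex-1-en-1-yl]-5,9-dimethylundeca-2,4,6,8-tetraen-10-ynal | CC1=C(C#C/C(C)=C/C=C/C(C)=C/C=C/C=O)C(C)(C)C[C@H](O[Si](C)(C)C(C)(C)C)C1
F2 | step 15 | tert-butyl{[(1R)-4-[(3E,5E,7E,9E)-12,12-dibromo-3,7-dimethyldodeca-3,5,7,9,11-pentaen-1-yn-1-yl]-3,5,5-trimethylcyclohex-3-en-1-yl]oxy}dimethylsilane | CC1=C(C#C/C(C)=C/C=C/C(C)=C/C=C/C=C(Br)Br)C(C)(C)C[C@H](O[Si](C)(C)C(C)(C)C)C1
F3 | step 15 | (E)-alkenylzirconocene chloride from 22, Cp2Zr(Cl) on C12 | Cl[Zr](C1C=CC=C1)(C1C=CC=C1)/C=C/C=C(C)/C=C/[C@@]1(O[Si](C)(C)C)C(C)(C)C[C@H](O[Si](C)(C)C)C[C@@]1(C)O[Si](C)(C)C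
F4 | step 15 | (13Z)-13-bromo-20-nor analogue of 25 | CC1=C(C#C/C(C)=C/C=C/C(C)=C/C=C/C=C(Br)/C=C/C=C(C)/C=C/[C@@]2(O[Si](C)(C)C)C(C)(C)C[C@H](O[Si](C)(C)C)C[C@@]2(C)O[Si](C)(C)C)C(C)(C)C[C@H](O[Si](C)(C)C(C)(C)C)C1
F5 | step 12 | (2E)-5-[(4R)-4-hydroxy-2,6,6-trimethylcyclohex-1-en-1-yl]-3-methylpent-2-en-4-ynal | CC1=C(C#C/C(C)=C/C=O)C(C)(C)C[C@H](O)C1
F6 | step 12 | (2E)-5-[(1S,3S,6S)-3-hydroxy-1,5,5-trimethyl-7-oxabicyclo[4.1.0]heptan-6-yl]-3-methylpent-2-en-4-ynal (epoxide cis to the hydroxyl) | O=C/C=C(C)/C#C[C@@]12C(C)(C)C[C@H](O)C[C@]1(C)O2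
F7 | step 12 | (2E)-3-methyl-5-[(1S,2R,4S)-1,2,4-trihydroxy-2,6,6-trimethylcyclohexyl]pent-2-en-4-ynal | O=C/C=C(C)/C#C[C@@]1(O)C(C)(C)C[C@H](O)C[C@@]1(C)O
F8 | step 8 | tert-butyl{[(1R)-4-[(3E,5E,7E,9E)-10-iodo-3,7-dimethyldeca-3,5,7,9-tetraen-1-yn-1-yl]-3,5,5-trimethylcyclohex-3-en-1-yl]oxy}dimethylsilane | CC1=C(C#C/C(C)=C/C=C/C(C)=C/C=C/I)C(C)(C)C[C@H](O[Si](C)(C)C(C)(C)C)C1
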